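At early times the dawn run loses substrate quickly, so the examination starts there.

| flask | substrate | reagent | free catalyst | temperature | remark | time |
|---|---|---|---|---|---|---|
| dawn | 0.056 M | 0.55 equiv | 17 mol% | 5 °C | run made earlier |  |
| epsilon | 0.056 M | 1.10 equiv | 17 mol% | 5 °C |  | 10 h |
| delta | 0.056 M | 1.10 equiv | 17 mol% | 30 °C |  | 10 h |

dawn run (percent of the substrate charged)

| time / h | substrate / % | product / % | catalyst intermediate A / % | catalyst intermediate B / % |
|---|---|---|---|---|
| 0.500 | 95.1 | 0 | 5.0 | 0.6 |
| 1.00 | 92.7 | 0.2 | 6.4 | 1.3 |
| 1.50 | 90.5 | 0.5 | 7.6 | 2.5 |
| 2.00 | 88.0 | 0.4 | 7.3 | 3.8 |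
| 2.50 | 85.9 | 0.8 | 7.3 | 3.5 |
| 3.00 | 85.7 | 1.0 | 7.2 | 4.7 |

(scatter of a reading: 0.5 percentage points)

- the numbers in the tables scatter by 0.5 percentage points (one standard deviation)
- the earlier runs do not show what temperature does; that part of a forecast is a guess

- which of these there is most of at the end, counted by the substrate in it, epsilon (product / catalyst intermediate A / catalyst intermediate B / substrate)
- which of these there is most of at the end, counted by the substrate in it, delta (product / catalyst intermediate A / catalyst intermediate B / substrate)
- amount of the one of these that there is most of at the end, in percent of the substrate charged, epsilon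
- amount of the one of these that there is most of at the end, in percent of the substrate charged, delta

What stands nearly still in the dawn run? Catalyst intermediate A does: it reads 7.3 % at 2.00 h and 7.2 % at 3.00 h, a flat stretch within the scatter (a quasi-steady state).

And the substrate over that stretch? It falls from 88.0 % to 85.7 %, a slope of 0.0230 /h. I call this the drain, the fraction of the substrate charge lost per hour once catalyst intermediate A has stopped rising.

Why not take the earlier slope? From 0.500 h to 2.00 h the reading is 0.0473 /h, twice the drain, but catalyst intermediate A was still filling then, so that slope does not describe the flat stretch.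

How good is a slope from two readings? Poor: carried to the end of epsilon, it is uncertain by 4.9 percentage points.

And the weak spot? Catalyst intermediate B still climbs, and the dawn run has one reagent charge, so no reading shows what doubling the reagent does. I freeze the drain anyway and accept that risk.

Then epsilon? From the last reading, the frozen drain leaves 69.6 % substrate at 10 h. The other forms together share 30.4 %, so in this reckoning epsilon ends with more substrate than the other forms together.

And delta? Temperature is unread, so I guess a factor of 5 on the drain. In this reckoning the charge then lasts 8.70 h, less than the 10 h allowed. So my estimate for delta has product leading, at about 83.0 % once the catalyst loading is set aside as bound.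

The forecast names substrate at 74 % for epsilon and product at 68 % for delta, the same leaders as mine, higher than my figure in epsilon and lower in delta, where its grounds include "guessing a rate rise of 4–8 times".

Epsilon ends with substrate at 69.9 %, and delta ends with product at 56.0 %.

    reagent + catalyst intermediate A → catalyst intermediate B (k = 13.0 /M/h, Ea = 58.0 kJ/mol)
    catalyst intermediate A → spent catalyst (k = 0.0350 /h, Ea = 102 kJ/mol)
    catalyst intermediate B ⇌ released group + catalyst intermediate C (K = 4.10 M, k = 0.380 /h, Ea = 85.0 kJ/mol, ΔH = −51.0 kJ/mol)
    catalyst intermediate C → free catalyst + product (k = 0.860 /h, Ea = 83.0 kJ/mol)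
    substrate + free catalyst → catalyst intermediate A (k = 12.0 /M/h, Ea = 61.0 kJ/mol)
    (constants at 5 °C)

At the end of delta, spent catalyst stands at 96.9 % of the catalyst charged, with 1.87 % free catalyst. Measured over the second stretch of each flask, from 5.00 h to 10.0 h, the drain is 0.0217 /h in epsilon, close to the frozen value. In delta, at 30 °C, it is 0.0139 /h, lower than the frozen value. Left for 100 h, delta still holds 25.7 % substrate.

The numbers in the tables come from a simulation with constants of no real substance, and the scatter is random.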